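**Strategy.** The target (lutein 3‑O‑palmitate) is cut at the C8–C9 sp2–sp2 single bond (carotenoid numbering), between the vinyl group C7=C8 on the palmitoyloxy‑trimethylcyclohexene ring (ring A) and the methyl‑bearing chain carbon C9. A final Stille coupling joins a ring A dienylstannane, already esterified at C3, with an octaenyl C9 iodide ending in the free hydroxy cyclohexene ring (ring B). The step exploits that both flanking alkenes (7E, 9E) can be preset and coupled with retention, and that the carbinols C3 and C3' lie on different fragments, so the monoester regiochemistry is fixed without protecting groups and the coupling delivers the target directly.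

Key step: step 15

Assumption: (R)‑α‑ionone (7) and (4R,6R)‑actinol (1) are bought as single enantiomers; chain carbons are named by carotenoid numbering (ring A C1–C6, chain C7–C15 and C15'–C7', ring B C1'–C6').

**Ring A fragment**

Step 1
Reactants: 1 (4R,6R)-4-hydroxy-2,2,6-trimethylcyclohexanone (actinol); 2 hexadecanoyl chloride (palmitoyl chloride)
Product: 3 (1R,3R)-3,5,5-trimethyl-4-oxocyclohexyl hexadecanoate
Conditions: pyridine, DMAP (cat.), CH2Cl2, 0 °C to rt
Reagents that add atoms: none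
Why: Acylation of the secondary alcohol with an acid chloride under nucleophilic catalysis (esterification) should proceed without touching the hindered ketone or either stereocentre.

Step 2
Reactants: 3 (1R,3R)-3,5,5-trimethyl-4-oxocyclohexyl hexadecanoate
Product: 4 (1R)-3,5,5-trimethyl-4-{[(trifluoromethyl)sulfonyl]oxy}cyclohex-3-en-1-yl hexadecanoate
Conditions: Tf2O, 2,6-di-tert-butyl-4-methylpyridine, CH2Cl2, 0 °C to rt
Reagents that add atoms: trifluoromethanesulfonic anhydride O=S(=O)(OS(=O)(=O)C(F)(F)F)C(F)(F)F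
Why: Enol triflate formation (O‑sulfonylation of the ketone followed by loss of its only α‑proton, the other α‑carbon being quaternary) should give a single tetrasubstituted alkenyl triflate under weakly basic conditions that leave the ester α‑CH2 and the carbinol centre untouched.

Step 3
Reactants: 4 (1R)-3,5,5-trimethyl-4-{[(trifluoromethyl)sulfonyl]oxy}cyclohex-3-en-1-yl hexadecanoate; 5 (E)-1,2-bis(tributylstannyl)ethene (3 equiv)
Product: 6 (1R)-3,5,5-trimethyl-4-[(E)-2-(tributylstannyl)ethenyl]cyclohex-3-en-1-yl hexadecanoate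
Conditions: Pd2(dba)3 (5 mol%), AsPh3 (40 mol%), NMP, 60 °C, dark
Reagents that add atoms: none
Why: Stille coupling of an alkenyl triflate with an excess of the symmetrical distannane should stop at mono‑coupling and carries the E geometry of the distannane into the new C7=C8 vinylstannane with retention.

**Ring B aldehyde**

Step 4
Reactants: 7 (3E)-4-[(1R)-2,6,6-trimethylcyclohex-2-en-1-yl]but-3-en-2-one ((R)-α-ionone); 8 diethyl (cyanomethyl)phosphonate
Product: 9 (2E,4E)-3-methyl-5-[(1R)-2,6,6-trimethylcyclohex-2-en-1-yl]penta-2,4-dienenitrile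
Conditions: NaH, THF, 0 °C to rt; chromatography
Reagents that add atoms: none
Why: Horner–Wadsworth–Emmons olefination of the methyl ketone should favour the 2E nitrile (the 2Z isomer is removed by chromatography) and the aprotic conditions leave the ring stereocentre intact.

Step 5
Reactants: 9 (2E,4E)-3-methyl-5-[(1R)-2,6,6-trimethylcyclohex-2-en-1-yl]penta-2,4-dienenitrile
Product: 10 (2E,4E)-3-methyl-5-[(1R)-2,6,6-trimethyl-4-oxocyclohex-2-en-1-yl]penta-2,4-dienenitrile
Conditions: t-BuOOH (70% aq), NaOCl (aq), K2CO3, MeCN, −5 to 0 °C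
Reagents that add atoms: tert-butyl hydroperoxide CC(C)(C)OO
Why: Radical allylic C–H oxidation with t‑BuOOH/hypochlorite should attack the only unhindered secondary allylic CH2 of the ring (carotenoid C3') and give the enone, since the dienenitrile is electron‑poor and the tertiary C–H next to the gem‑dimethyl group is shielded.

Step 6
Reactants: 10 (2E,4E)-3-methyl-5-[(1R)-2,6,6-trimethyl-4-oxocyclohex-2-en-1-yl]penta-2,4-dienenitrile
Product: 11 (2E,4E)-5-[(1R,4R)-4-hydroxy-2,6,6-trimethylcyclohex-2-en-1-yl]-3-methylpenta-2,4-dienenitrile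
Conditions: K[HB(s-Bu)3], THF, −78 °C
Reagents that add atoms: none
Why: 1,2‑Reduction of the β,β‑disubstituted cyclohexenone by a bulky borohydride should occur anti to the pseudoaxial methyl of the gem‑dimethyl group, which lies on the face opposite to the pseudoaxial side chain (substrate control), so that the new carbinol (4R) is trans to the side chain.

Step 7
Reactants: 11 (2E,4E)-5-[(1R,4R)-4-hydroxy-2,6,6-trimethylcyclohex-2-en-1-yl]-3-methylpenta-2,4-dienenitrile
Product: 13 (2E,4E)-5-[(1R,4R)-4-hydroxy-2,6,6-trimethylcyclohex-2-en-1-yl]-3-methylpenta-2,4-dienal, via N-aluminated aldimine 12 (not isolated)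
Conditions: i-Bu2AlH (3 equiv), CH2Cl2, −78 °C; then aq. potassium sodium tartrate
Reagents that add atoms: water O
Why: Partial reduction of the conjugated nitrile by i‑Bu2AlH stops at the N‑aluminated imine, which is hydrolysed on work‑up to the dienal, while the alcohol merely consumes one hydride equivalent.

**Chain fragment (C9 to C12')**

Step 8
Reactants: 14 but-2-yn-1-ol
Product: 16 (2E)-3-iodobut-2-en-1-ol, via alkenylzirconocene 15 (not isolated)
Conditions: i-Bu2AlH (1 equiv), THF, 0 °C; then Cp2ZrCl2/i-Bu2AlH (Cp2Zr(H)Cl in situ), rt; then I2, −78 to 0 °C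
Reagents that add atoms: iodine II
Why: Hydrozirconation of the aluminium alkoxide of the alkynol is a syn addition that places zirconium on C3, remote from the alkoxide, and iodinolysis with retention should give the E alkenyl iodide.

Step 9
Reactants: 16 (2E)-3-iodobut-2-en-1-ol
Product: 17 (2E)-1-bromo-3-iodobut-2-ene
Conditions: CBr4, PPh3, CH2Cl2, 0 °C
Reagents that add atoms: carbon tetrabromide BrC(Br)(Br)Br
Why: Appel bromination converts the primary allylic alcohol into the bromide under neutral conditions without allylic transposition or loss of the alkenyl iodide.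

Step 10
Reactants: 17 (2E)-1-bromo-3-iodobut-2-ene
Product: 18 diethyl [(2E)-3-iodobut-2-en-1-yl]phosphonate
Conditions: P(OEt)3 (neat), 90 °C
Reagents that add atoms: triethyl phosphite CCOP(OCC)OCC
Why: The Michaelis–Arbuzov reaction occurs at the primary allylic bromide, the alkenyl iodide being inert to the phosphite.

Step 11
Reactants: 18 diethyl [(2E)-3-iodobut-2-en-1-yl]phosphonate; 19 (2E,4E,6E)-2,7-dimethylocta-2,4,6-trienedial (2.5 equiv)
Product: 20 (2E,4E,6E,8E,10E)-11-iodo-2,7-dimethyldodeca-2,4,6,8,10-pentaenal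
Conditions: NaN(SiMe3)2, THF, −78 °C; anion added slowly to 19, −78 to 0 °C, dark
Reagents that add atoms: none
Why: Horner–Wadsworth–Emmons olefination of an allylic phosphonate anion with an enal is E‑selective, and slow addition of the anion to an excess of the symmetrical dialdehyde should restrict the reaction to one aldehyde group.

Step 12
Reactants: 20 (2E,4E,6E,8E,10E)-11-iodo-2,7-dimethyldodeca-2,4,6,8,10-pentaenal
Product: 21 (2E,4E,6E,8E,10E)-11-iodo-2,7-dimethyldodeca-2,4,6,8,10-pentaen-1-ol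
Conditions: NaBH4, MeOH/THF, 0 °C, dark
Reagents that add atoms: none
Why: Borohydride 1,2‑reduction of the polyenal gives the allylic alcohol and leaves the alkenyl iodide and the polyene untouched.

Step 13
Reactants: 21 (2E,4E,6E,8E,10E)-11-iodo-2,7-dimethyldodeca-2,4,6,8,10-pentaen-1-ol
Product: 22 [(2E,4E,6E,8E,10E)-11-iodo-2,7-dimethyldodeca-2,4,6,8,10-pentaen-1-yl]triphenylphosphonium bromide
Conditions: PPh3·HBr, MeOH, rt, dark
Reagents that add atoms: triphenylphosphine hydrobromide Br.c1ccc(cc1)P(c1ccccc1)c1ccccc1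
Why: Acid‑promoted ionisation of the polyenyl allylic alcohol and capture of the delocalised cation by PPh3 at the primary terminus is the standard way from polyenols to Wittig salts and keeps the conjugated E polyene.

**Assembly**

Step 14
Reactants: 22 [(2E,4E,6E,8E,10E)-11-iodo-2,7-dimethyldodeca-2,4,6,8,10-pentaen-1-yl]triphenylphosphonium bromide; 13 (2E,4E)-5-[(1R,4R)-4-hydroxy-2,6,6-trimethylcyclohex-2-en-1-yl]-3-methylpenta-2,4-dienal
Product: 24 (1R,4R)-4-[(1E,3E,5E,7E,9E,11E,13E,15E)-16-iodo-3,7,12-trimethylheptadeca-1,3,5,7,9,11,13,15-octaen-1-yl]-3,5,5-trimethylcyclohex-2-en-1-ol, via 5Z isomer 23 (not isolated)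
Conditions: NaOMe, MeOH/CH2Cl2, 0 °C to rt; then EtOAc, 60 °C, dark
Reagents that add atoms: none
Why: Wittig olefination of the polyenyl ylide with the dienal forms the C11'=C12' bond, the sterically hindered 5Z isomer formed alongside should equilibrate to the E isomer on gentle heating, and methoxide tolerates both the free hydroxyl and the alkenyl iodide.

Step 15
Reactants: 6 (1R)-3,5,5-trimethyl-4-[(E)-2-(tributylstannyl)ethenyl]cyclohex-3-en-1-yl hexadecanoate; 24 (1R,4R)-4-[(1E,3E,5E,7E,9E,11E,13E,15E)-16-iodo-3,7,12-trimethylheptadeca-1,3,5,7,9,11,13,15-octaen-1-yl]-3,5,5-trimethylcyclohex-2-en-1-ol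
Product: 25 (1R)-4-[(1E,3E,5E,7E,9E,11E,13E,15E,17E)-18-[(1R,4R)-4-hydroxy-2,6,6-trimethylcyclohex-2-en-1-yl]-3,7,12,16-tetramethyloctadeca-1,3,5,7,9,11,13,15,17-nonaen-1-yl]-3,5,5-trimethylcyclohex-3-en-1-yl hexadecanoate (target)
Conditions: Pd2(dba)3 (5 mol%), AsPh3 (40 mol%), NMP, 25–40 °C, dark, argon; aq. KF work-up
Reagents that add atoms: none
Why: Zerovalent palladium inserts into the C9–I bond of 24 with retention, the C8 vinyl group of 6 is transferred from tin to palladium (AsPh3 as a weakly bound ligand speeds this step) and reductive elimination forms the C8–C9 sp2–sp2 bond. The closest known reaction type is the Stille coupling of dienylstannanes with trisubstituted alkenyl iodides used in retinoid and carotenoid polyene synthesis. No ring is closed and no stereocentre is formed; the 7E and 9E geometries are set in 6 and 24 and are carried over with retention. The step needs chemoselectivity for the alkenyl iodide over the palmitate ester and the free allylic hydroxyl of ring B, which the neutral, base‑free conditions secure. It also needs integrity of the nonaene, which room temperature, exclusion of light and oxygen and a short reaction time should secure. Because the ester is already on ring A and the free carbinol on ring B, the coupling fixes the monoester regiochemistry and gives 25 directly.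

**Compound list**

1 | (4R,6R)-4-hydroxy-2,2,6-trimethylcyclohexanone (actinol) | C[C@@H]1C[C@@H](O)CC(C)(C)C1=O | starting material
2 | hexadecanoyl chloride (palmitoyl chloride) | CCCCCCCCCCCCCCCC(Cl)=O | starting material
3 | (1R,3R)-3,5,5-trimethyl-4-oxocyclohexyl hexadecanoate | C[C@@H]1C[C@@H](OC(=O)CCCCCCCCCCCCCCC)CC(C)(C)C1=O | intermediate
4 | (1R)-3,5,5-trimethyl-4-{[(trifluoromethyl)sulfonyl]oxy}cyclohex-3-en-1-yl hexadecanoate | CCCCCCCCCCCCCCCC(=O)O[C@@H]1CC(C)=C(OS(=O)(=O)C(F)(F)F)C(C)(C)C1 | intermediate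
5 | (E)-1,2-bis(tributylstannyl)ethene | CCCC[Sn](CCCC)(CCCC)/C=C/[Sn](CCCC)(CCCC)CCCC | starting material
6 | (1R)-3,5,5-trimethyl-4-[(E)-2-(tributylstannyl)ethenyl]cyclohex-3-en-1-yl hexadecanoate | CCCCCCCCCCCCCCCC(=O)O[C@@H]1CC(C)=C(/C=C/[Sn](CCCC)(CCCC)CCCC)C(C)(C)C1 | intermediate
7 | (3E)-4-[(1R)-2,6,6-trimethylcyclohex-2-en-1-yl]but-3-en-2-one ((R)-α-ionone) | CC(=O)/C=C/[C@H]1C(C)=CCCC1(C)C | starting material
8 | diethyl (cyanomethyl)phosphonate | CCOP(=O)(CC#N)OCC | starting material
9 | (2E,4E)-3-methyl-5-[(1R)-2,6,6-trimethylcyclohex-2-en-1-yl]penta-2,4-dienenitrile | N#C/C=C(C)/C=C/[C@H]1C(C)=CCCC1(C)C | intermediate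
10 | (2E,4E)-3-methyl-5-[(1R)-2,6,6-trimethyl-4-oxocyclohex-2-en-1-yl]penta-2,4-dienenitrile | N#C/C=C(C)/C=C/[C@H]1C(C)=CC(=O)CC1(C)C | intermediate
11 | (2E,4E)-5-[(1R,4R)-4-hydroxy-2,6,6-trimethylcyclohex-2-en-1-yl]-3-methylpenta-2,4-dienenitrile | N#C/C=C(C)/C=C/[C@H]1C(C)=C[C@H](O)CC1(C)C | intermediate
12 | N-aluminated aldimine (O,N-bis(diisobutylaluminio) derivative of the aldimine of 13) | CC(C)C[Al](CC(C)C)N=C/C=C(C)/C=C/[C@H]1C(C)=C[C@H](O[Al](CC(C)C)CC(C)C)CC1(C)C | intermediate (not isolated)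
13 | (2E,4E)-5-[(1R,4R)-4-hydroxy-2,6,6-trimethylcyclohex-2-en-1-yl]-3-methylpenta-2,4-dienal | O=C/C=C(C)/C=C/[C@H]1C(C)=C[C@H](O)CC1(C)C | intermediate
14 | but-2-yn-1-ol | CC#CCO | starting material
15 | alkenylzirconocene: chlorobis(cyclopentadienyl)[(2E)-4-(diisobutylaluminiooxy)but-2-en-2-yl]zirconium | CC(C)C[Al](CC(C)C)OC/C=C(C)/[Zr](Cl)(C1C=CC=C1)C1C=CC=C1 | intermediate (not isolated)
16 | (2E)-3-iodobut-2-en-1-ol | OC/C=C(C)/I | intermediate
17 | (2E)-1-bromo-3-iodobut-2-ene | BrC/C=C(C)/I | intermediate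
18 | diethyl [(2E)-3-iodobut-2-en-1-yl]phosphonate | CCOP(=O)(OCC)C/C=C(C)/I | intermediate
19 | (2E,4E,6E)-2,7-dimethylocta-2,4,6-trienedial | O=C/C(C)=C/C=C/C=C(C)/C=O | starting material
20 | (2E,4E,6E,8E,10E)-11-iodo-2,7-dimethyldodeca-2,4,6,8,10-pentaenal | I/C(C)=C/C=C/C(C)=C/C=C/C=C(C)/C=O | intermediate
21 | (2E,4E,6E,8E,10E)-11-iodo-2,7-dimethyldodeca-2,4,6,8,10-pentaen-1-ol | I/C(C)=C/C=C/C(C)=C/C=C/C=C(C)/CO | intermediate
22 | [(2E,4E,6E,8E,10E)-11-iodo-2,7-dimethyldodeca-2,4,6,8,10-pentaen-1-yl]triphenylphosphonium bromide | I/C(C)=C/C=C/C(C)=C/C=C/C=C(C)/C[P+](c1ccccc1)(c1ccccc1)c1ccccc1.[Br-] | intermediate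
23 | 5Z isomer of 24: (1R,4R)-4-[(1E,3E,5Z,7E,9E,11E,13E,15E)-16-iodo-3,7,12-trimethylheptadeca-1,3,5,7,9,11,13,15-octaen-1-yl]-3,5,5-trimethylcyclohex-2-en-1-ol | I/C(C)=C/C=C/C(C)=C/C=C/C=C(C)/C=C\C=C(C)\C=C\[C@H]1C(C)=C[C@H](O)CC1(C)C | intermediate (not isolated)
24 | (1R,4R)-4-[(1E,3E,5E,7E,9E,11E,13E,15E)-16-iodo-3,7,12-trimethylheptadeca-1,3,5,7,9,11,13,15-octaen-1-yl]-3,5,5-trimethylcyclohex-2-en-1-ol | I/C(C)=C/C=C/C(C)=C/C=C/C=C(C)/C=C/C=C(C)/C=C/[C@H]1C(C)=C[C@H](O)CC1(C)C | intermediate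
25 | (1R)-4-[(1E,3E,5E,7E,9E,11E,13E,15E,17E)-18-[(1R,4R)-4-hydroxy-2,6,6-trimethylcyclohex-2-en-1-yl]-3,7,12,16-tetramethyloctadeca-1,3,5,7,9,11,13,15,17-nonaen-1-yl]-3,5,5-trimethylcyclohex-3-en-1-yl hexadecanoate | CCCCCCCCCCCCCCCC(=O)O[C@@H]1CC(C)=C(/C=C/C(C)=C/C=C/C(C)=C/C=C/C=C(C)/C=C/C=C(C)/C=C/[C@H]2C(C)=C[C@H](O)CC2(C)C)C(C)(C)C1 | target

**Totals**

Total step count: 15. Longest linear sequence: 8 steps (steps 8 to 15, from but-2-yn-1-ol 14).

**Steps most likely to fail**

Step 15 (key step). Transfer of the bulky dienyl group from tin to palladium may be slower than palladium‑ or light‑induced E/Z scrambling and reductive deiodination of the octaenyl iodide. The fallback replaces tin by boron and sets out from 6. Iododestannylation (I2, CH2Cl2, 0 °C) should give (1R)-4-[(E)-2-iodoethenyl]-3,5,5-trimethylcyclohex-3-en-1-yl hexadecanoate F1. Miyaura borylation (bis(pinacolato)diboron, PdCl2(PPh3)2, PPh3, KOPh, toluene, 50 °C) should give (1R)-3,5,5-trimethyl-4-[(E)-2-(4,4,5,5-tetramethyl-1,3,2-dioxaborolan-2-yl)ethenyl]cyclohex-3-en-1-yl hexadecanoate F2. Thallium‑accelerated Suzuki–Miyaura coupling of F2 with 24 (Pd(PPh3)4, TlOEt, THF/H2O, rt, dark) forms the same C8–C9 bond and comes back to the route at 25.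

Step 3. Tin‑to‑palladium transfer at the crowded palladium centre derived from the tetrasubstituted triflate may be slow, so that double coupling and protodestannylation of the distannane compete. The fallback builds the vinylstannane through the alkyne and sets out from 4. Sonogashira coupling with ethynyltrimethylsilane (PdCl2(PPh3)2, CuI, Et3N, DMF, 60 °C) should give (1R)-3,5,5-trimethyl-4-[(trimethylsilyl)ethynyl]cyclohex-3-en-1-yl hexadecanoate F3. Buffered desilylation (Bu4NF, AcOH, THF, 0 °C, ester‑safe) should give (1R)-4-ethynyl-3,5,5-trimethylcyclohex-3-en-1-yl hexadecanoate F4. Palladium‑catalysed syn hydrostannylation (Bu3SnH, PdCl2(PPh3)2 cat., THF, 0 °C) should place tin at the terminal carbon, because the ring blocks the internal position, and comes back to the route at 6.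

Step 6. Facial selectivity of the hydride addition may be poor if the side chain does not control the ring conformation as assumed. The fallback sets out from 10. Luche reduction (NaBH4, CeCl3·7H2O, MeOH, −20 °C) would give 11 together with its carbinol epimer (2E,4E)-5-[(1R,4S)-4-hydroxy-2,6,6-trimethylcyclohex-2-en-1-yl]-3-methylpenta-2,4-dienenitrile F5, which is separated. Mitsunobu inversion of F5 (4-nitrobenzoic acid, PPh3, diisopropyl azodicarboxylate, THF, 0 °C) should give (1R,4R)-4-[(1E,3E)-4-cyano-3-methylbuta-1,3-dien-1-yl]-3,5,5-trimethylcyclohex-2-en-1-yl 4-nitrobenzoate F6. Methanolysis (K2CO3, MeOH, rt) comes back to the route at 11.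

**Further compounds**

F1 | step 15 | (1R)-4-[(E)-2-iodoethenyl]-3,5,5-trimethylcyclohex-3-en-1-yl hexadecanoate | CCCCCCCCCCCCCCCC(=O)O[C@@H]1CC(C)=C(/C=C/I)C(C)(C)C1
F2 | step 15 | (1R)-3,5,5-trimethyl-4-[(E)-2-(4,4,5,5-tetramethyl-1,3,2-dioxaborolan-2-yl)ethenyl]cyclohex-3-en-1-yl hexadecanoate | CCCCCCCCCCCCCCCC(=O)O[C@@H]1CC(C)=C(/C=C/B2OC(C)(C)C(C)(C)O2)C(C)(C)C1
F3 | step 3 | (1R)-3,5,5-trimethyl-4-[(trimethylsilyl)ethynyl]cyclohex-3-en-1-yl hexadecanoate | CCCCCCCCCCCCCCCC(=O)O[C@@H]1CC(C)=C(C#C[Si](C)(C)C)C(C)(C)C1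
F4 | step 3 | (1R)-4-ethynyl-3,5,5-trimethylcyclohex-3-en-1-yl hexadecanoate | CCCCCCCCCCCCCCCC(=O)O[C@@H]1CC(C)=C(C#C)C(C)(C)C1
F5 | step 6 | (2E,4E)-5-[(1R,4S)-4-hydroxy-2,6,6-trimethylcyclohex-2-en-1-yl]-3-methylpenta-2,4-dienenitrile | N#C/C=C(C)/C=C/[C@H]1C(C)=C[C@@H](O)CC1(C)C
F6 | step 6 | (1R,4R)-4-[(1E,3E)-4-cyano-3-methylbuta-1,3-dien-1-yl]-3,5,5-trimethylcyclohex-2-en-1-yl 4-nitrobenzoate | N#C/C=C(C)/C=C/[C@H]1C(C)=C[C@H](OC(=O)c2ccc(cc2)[N+](=O)[O-])CC1(C)C
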